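**Retrosynthetic overview**

1. Rings: A = para-phenylene, B = trioxygenated benzoyl ring, C = meta-phenylene (CH2/O), D = ring with OH, OAr and CH2CH2. Marchantin G ⇐ (BBr3: two OMe and the dioxolane) macrocyclic phenol 23 ⇐ (dehydrogenation) macrocyclic 2-aryloxycyclohex-2-enone 20; ring D is carried non-aromatic and aromatised last.
2. Enabling feature: ring D is an ortho-aryloxyphenol whose ether carbon lies between the C–OH carbon and the CH2CH2-bearing carbon. These three carbons map onto C-1 (C=O), C-2 (electrophilic epoxide carbon) and C-3 of a 3-alkyl-2,3-epoxycyclohexanone.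
3. Key disconnection: the bond between the ring C oxygen and the ring D ether carbon of 20 ⇐ seco epoxy ketone 17. Fluoride frees the ring C phenoxide, which closes the 18-membered ring at C-2; loss of water gives the enone.
4. 17 ⇐ enone 16 (nucleophilic epoxidation) ⇐ styrene 13 + 3-bromocyclohex-2-enone 14 (hydroboration/B-alkyl Suzuki); 13 ⇐ phenol 11 + boronic acid 12 (Chan–Lam, ring A–O–ring B ether).
5. 11 ⇐ (ketalisation) deoxybenzoin 10 ⇐ Weinreb amide 6 (ring B) + benzylic Grignard reagent 7 (ring C). Ring order: A, B, C bought aromatic; cyclohexenone D attached (step 7); macrocycle (step 9); ring D arene (step 10).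

Key step: step 9

Remark: marchantin G is treated as achiral and conformationally mobile (no stereocentre, no stable atropisomer); the stereocentres of racemic 17 and of 19 vanish when ring D becomes planar.

**Route**

Step 1
Reactants: 1 3-hydroxybenzyl alcohol
Product: 3 [3-(triisopropylsilyloxy)phenyl]methanol, via sodium phenoxide 2 (not isolated)
Conditions: NaH (1.0 equiv), THF/DMF, 0 °C; then TIPSCl (1.0 equiv), 0 °C to rt
Reagents that add atoms: chlorotriisopropylsilane (TIPSCl), CC(C)[Si](Cl)(C(C)C)C(C)C
Why: Selective O-silylation of a phenoxide: one equivalent of NaH deprotonates only the phenol, which is far more acidic than the benzylic alcohol, and the hindered silyl chloride is captured by that phenoxide.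

Step 2
Reactants: 3 [3-(triisopropylsilyloxy)phenyl]methanol
Product: 4 3-(triisopropylsilyloxy)benzyl chloride
Conditions: SOCl2, pyridine, CH2Cl2, 0 °C to rt
Reagents that add atoms: thionyl chloride, O=S(Cl)Cl
Why: Deoxychlorination of a benzylic alcohol with thionyl chloride (chlorosulfite, then chloride substitution) under buffered conditions that an aryl triisopropylsilyl ether should tolerate.

Step 3
Reactants: 5 3-hydroxy-4,5-dimethoxybenzoic acid
Product: 6 3-hydroxy-N,4,5-trimethoxy-N-methylbenzamide
Conditions: MeNH(OMe)·HCl, EDC·HCl, HOBt, i-Pr2NEt, CH2Cl2, 0 °C to rt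
Reagents that add atoms: N,O-dimethylhydroxylamine hydrochloride, CNOC.Cl
Why: Carbodiimide amide coupling to the Weinreb amide; the amine should outcompete the free meta-phenol for the active ester.

Step 4
Reactants: 6 3-hydroxy-N,4,5-trimethoxy-N-methylbenzamide; 4 3-(triisopropylsilyloxy)benzyl chloride
Product: 10 1-(3-hydroxy-4,5-dimethoxyphenyl)-2-[3-(triisopropylsilyloxy)phenyl]ethan-1-one, via Grignard reagent 7 (not isolated), via magnesium phenoxide 8 (not isolated), via tetrahedral chelate 9 (not isolated)
Conditions: 4, Mg, THF, 0 °C (gives 7); 6, t-BuMgCl (1.0 equiv), THF, −20 °C (gives 8); 7 (1.5 equiv) added, −20 to 0 °C; then 1 M HCl, 0 °C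
Reagents that add atoms: none
Why: Weinreb ketone synthesis with a benzylic Grignard reagent: the N-methoxy chelate 9 survives until work-up so that only one addition occurs, and the phenol is parked as its magnesium phenoxide, which sits meta to the carbonyl group and does not deactivate it.

Step 5
Reactants: 10 1-(3-hydroxy-4,5-dimethoxyphenyl)-2-[3-(triisopropylsilyloxy)phenyl]ethan-1-one
Product: 11 2,3-dimethoxy-5-{2-[3-(triisopropylsilyloxy)benzyl]-1,3-dioxolan-2-yl}phenol
Conditions: ethylene glycol, TsOH·H2O (cat.), benzene, reflux, Dean–Stark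
Reagents that add atoms: ethylene glycol, OCCO
Why: Acid-catalysed ketalisation with azeotropic removal of water; the dioxolane masks the only other enolisable position (the deoxybenzoin CH2) for the base-mediated steps 7 to 10 and is installed before the acid-sensitive styrene is present.

Step 6
Reactants: 11 2,3-dimethoxy-5-{2-[3-(triisopropylsilyloxy)benzyl]-1,3-dioxolan-2-yl}phenol; 12 (4-vinylphenyl)boronic acid
Product: 13 2-[3,4-dimethoxy-5-(4-vinylphenoxy)phenyl]-2-[3-(triisopropylsilyloxy)benzyl]-1,3-dioxolane
Conditions: 12 (2 equiv), Cu(OAc)2 (2 equiv), pyridine (5 equiv), 4 Å MS, CH2Cl2, rt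
Reagents that add atoms: none
Why: Chan–Lam O-arylation of a phenol with an arylboronic acid at room temperature, which should tolerate the ortho-methoxy group, the silyl ether, the ketal and the vinyl group.

Step 7
Reactants: 13 2-[3,4-dimethoxy-5-(4-vinylphenoxy)phenyl]-2-[3-(triisopropylsilyloxy)benzyl]-1,3-dioxolane; 14 3-bromocyclohex-2-en-1-one
Product: 16 3-{2-[4-(2,3-dimethoxy-5-{2-[3-(triisopropylsilyloxy)benzyl]-1,3-dioxolan-2-yl}phenoxy)phenyl]ethyl}cyclohex-2-en-1-one, via alkylborane 15 (not isolated)
Conditions: 9-BBN (1.5 equiv), THF, 0 °C to rt; then 3 M aq. K3PO4, 14 (1.3 equiv), PdCl2(dppf) (5 mol %), DMF, rt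
Reagents that add atoms: none
Why: Anti-Markovnikov hydroboration of the styrene followed by B-alkyl Suzuki–Miyaura coupling with a β-bromo enone, a coupling partner of the vinylogous acyl halide class for which this reaction is well established.

Step 8
Reactants: 16 3-{2-[4-(2,3-dimethoxy-5-{2-[3-(triisopropylsilyloxy)benzyl]-1,3-dioxolan-2-yl}phenoxy)phenyl]ethyl}cyclohex-2-en-1-one
Product: 17 rac-(2R,3S)-2,3-epoxy-3-{2-[4-(2,3-dimethoxy-5-{2-[3-(triisopropylsilyloxy)benzyl]-1,3-dioxolan-2-yl}phenoxy)phenyl]ethyl}cyclohexan-1-one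
Conditions: t-BuOOH (5.5 M in decane, 3 equiv), DBU (1.5 equiv), CH2Cl2, 0 °C to rt
Reagents that add atoms: tert-butyl hydroperoxide, CC(C)(C)OO
Why: Weitz–Scheffer nucleophilic epoxidation under anhydrous conditions, chemoselective for the enone; the two new stereocentres are cis by ring fusion and racemic, and both are erased in step 9.

Step 9
Reactants: 17 rac-(2R,3S)-2,3-epoxy-3-{2-[4-(2,3-dimethoxy-5-{2-[3-(triisopropylsilyloxy)benzyl]-1,3-dioxolan-2-yl}phenoxy)phenyl]ethyl}cyclohexan-1-one
Product: 20 macrocyclic 2-aryloxycyclohex-2-en-1-one (ring-D enone of marchantin G ring-B dimethyl ether ethylene ketal), via cesium phenoxide 18 (not isolated), via cesium aldolate 19 (not isolated)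
Conditions: CsF (3 equiv), DMF, 70 °C, 17 added over 12 h by syringe pump (final 2 mM)
Reagents that add atoms: none
Why: Proposed new method: fluoride cleaves the aryl silyl ether, and cesium phenoxide 18, the only nucleophile in the molecule, opens the epoxide by SN2 attack at C-2 (alpha to the ring D ketone) to give aldolate 19, which after proton transfer loses hydroxide by E1cB elimination, so that the new O–C bond ends on the enol-ether carbon of enone 20. The closest known reaction type is the base-mediated intermolecular union of phenols with 2,3-epoxycyclohexanones to 2-aryloxycyclohex-2-enones; closing a macrocycle in this way is the untested part. The 18-membered ring closes in the 18-endo-tet mode of an epoxide opening (both epoxide carbons end inside the ring); the competing 17-exo attack at C-3 is disfavoured because C-3 is fully substituted whereas C-2 is secondary and activated by the adjacent carbonyl group. The one new stereocentre, C-2 of 19, is set anti to the C-3 oxygen by inversion, but both centres become sp2 in the dehydration, so the racemic nature of 17 has no consequence. The step needs O-alkylation by a single phenoxide and ring closure over oligomerisation: the dioxolane removes the acidic deoxybenzoin CH2 and keeps the bridge carbon sp3 (the same turn as a CH2 bridge), the ring B catechol is capped as methyl ethers, and slow addition holds 18 at millimolar concentration.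

Step 10
Reactants: 20 macrocyclic 2-aryloxycyclohex-2-en-1-one (ring-D enone of marchantin G ring-B dimethyl ether ethylene ketal)
Product: 23 marchantin G ring-B dimethyl ether ethylene ketal (macrocyclic phenol), via silyl dienol ether 21 (not isolated), via dienone tautomer 22 (not isolated)
Conditions: LDA (1.3 equiv), TMSCl (1.5 equiv), THF, −78 to 0 °C; then Pd(OAc)2 (1.1 equiv), MeCN, rt
Reagents that add atoms: none
Why: Saegusa–Ito oxidation: kinetic α′-deprotonation and silylation give the cross-conjugated dienol ether 21, Pd(OAc)2 dehydrogenates it to dienone 22, and 22 tautomerises irreversibly to the phenol, which aromatises ring D.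

Step 11
Reactants: 23 marchantin G ring-B dimethyl ether ethylene ketal (macrocyclic phenol)
Product: 24 marchantin G
Conditions: BBr3 (10 equiv), CH2Cl2, −78 to 0 °C; then H2O/THF, rt
Reagents that add atoms: water, O
Why: Lewis-acid ether cleavage: boron tribromide should cleave both aryl methyl ethers and open the dioxolane, whose bromo-ether/borate residue is hydrolysed to the ketone on aqueous work-up, while the diaryl ethers are untouched.

**Compound list**

1 | 3-hydroxybenzyl alcohol | OCc1cccc(O)c1 | starting material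
2 | sodium 3-(hydroxymethyl)phenoxide (not isolated) | OCc1cccc([O-])c1.[Na+] | intermediate
3 | [3-(triisopropylsilyloxy)phenyl]methanol | OCc1cccc(O[Si](C(C)C)(C(C)C)C(C)C)c1 | intermediate
4 | 3-(triisopropylsilyloxy)benzyl chloride | ClCc1cccc(O[Si](C(C)C)(C(C)C)C(C)C)c1 | intermediate
5 | 3-hydroxy-4,5-dimethoxybenzoic acid | OC(=O)c1cc(O)c(OC)c(OC)c1 | starting material
6 | 3-hydroxy-N,4,5-trimethoxy-N-methylbenzamide | CON(C)C(=O)c1cc(O)c(OC)c(OC)c1 | intermediate
7 | 3-(triisopropylsilyloxy)benzylmagnesium chloride (not isolated) | Cl[Mg]Cc1cccc(O[Si](C(C)C)(C(C)C)C(C)C)c1 | intermediate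
8 | chloromagnesium phenoxide of 6 (not isolated) | CON(C)C(=O)c1cc(O[Mg]Cl)c(OC)c(OC)c1 | intermediate
9 | tetrahedral magnesium chelate from 7 and 8 (not isolated) | CON(C)C(O[Mg]Cl)(Cc1cccc(O[Si](C(C)C)(C(C)C)C(C)C)c1)c1cc(O[Mg]Cl)c(OC)c(OC)c1 | intermediate
10 | 1-(3-hydroxy-4,5-dimethoxyphenyl)-2-[3-(triisopropylsilyloxy)phenyl]ethan-1-one | O=C(Cc1cccc(O[Si](C(C)C)(C(C)C)C(C)C)c1)c1cc(O)c(OC)c(OC)c1 | intermediate
11 | 2,3-dimethoxy-5-{2-[3-(triisopropylsilyloxy)benzyl]-1,3-dioxolan-2-yl}phenol | Oc1cc(cc(OC)c1OC)C1(Cc2cccc(O[Si](C(C)C)(C(C)C)C(C)C)c2)OCCO1 | intermediate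
12 | (4-vinylphenyl)boronic acid | C=Cc1ccc(cc1)B(O)O | starting material
13 | 2-[3,4-dimethoxy-5-(4-vinylphenoxy)phenyl]-2-[3-(triisopropylsilyloxy)benzyl]-1,3-dioxolane | C=Cc1ccc(cc1)Oc1cc(cc(OC)c1OC)C1(Cc2cccc(O[Si](C(C)C)(C(C)C)C(C)C)c2)OCCO1 | intermediate
14 | 3-bromocyclohex-2-en-1-one | O=C1C=C(Br)CCC1 | starting material
15 | B-alkyl-9-borabicyclo[3.3.1]nonane from 13 (boron on the terminal carbon; not isolated) | C1CCC2CCCC1B2CCc1ccc(cc1)Oc1cc(cc(OC)c1OC)C1(Cc2cccc(O[Si](C(C)C)(C(C)C)C(C)C)c2)OCCO1 | intermediate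
16 | 3-{2-[4-(2,3-dimethoxy-5-{2-[3-(triisopropylsilyloxy)benzyl]-1,3-dioxolan-2-yl}phenoxy)phenyl]ethyl}cyclohex-2-en-1-one | O=C1C=C(CCc2ccc(cc2)Oc2cc(cc(OC)c2OC)C2(Cc3cccc(O[Si](C(C)C)(C(C)C)C(C)C)c3)OCCO2)CCC1 | intermediate
17 | rac-(2R,3S)-2,3-epoxy-3-{2-[4-(2,3-dimethoxy-5-{2-[3-(triisopropylsilyloxy)benzyl]-1,3-dioxolan-2-yl}phenoxy)phenyl]ethyl}cyclohexan-1-one (cis-fused epoxide; one enantiomer drawn) | O=C1[C@@H]2O[C@]2(CCc2ccc(cc2)Oc2cc(cc(OC)c2OC)C2(Cc3cccc(O[Si](C(C)C)(C(C)C)C(C)C)c3)OCCO2)CCC1 | intermediate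
18 | cesium phenoxide of 17 after loss of the silyl group (racemic; not isolated) | O=C1[C@@H]2O[C@]2(CCc2ccc(cc2)Oc2cc(cc(OC)c2OC)C2(Cc3cccc([O-])c3)OCCO2)CCC1.[Cs+] | intermediate
19 | macrocyclic cesium aldolate, rac-(2S,3S)-2-aryloxy-3-oxidocyclohexanone with aryloxy anti to the C-3 oxygen (not isolated) | O=C1CCC[C@@]2([O-])[C@@H]1Oc1cccc(c1)CC1(OCCO1)c1cc(Oc3ccc(CC2)cc3)c(OC)c(OC)c1.[Cs+] | intermediate
20 | macrocyclic 2-aryloxycyclohex-2-en-1-one (ring-D enone of marchantin G ring-B dimethyl ether ethylene ketal) | O=C1CCCC2=C1Oc1cccc(c1)CC1(OCCO1)c1cc(Oc3ccc(CC2)cc3)c(OC)c(OC)c1 | intermediate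
21 | macrocyclic trimethylsilyl dienol ether of 20 (silyloxy diene in ring D; not isolated) | C[Si](C)(C)OC1=CCCC2=C1Oc1cccc(c1)CC1(OCCO1)c1cc(Oc3ccc(CC2)cc3)c(OC)c(OC)c1 | intermediate
22 | macrocyclic cyclohexa-2,5-dienone, keto tautomer of 23 (not isolated) | O=C1C=CCC2=C1Oc1cccc(c1)CC1(OCCO1)c1cc(Oc3ccc(CC2)cc3)c(OC)c(OC)c1 | intermediate
23 | marchantin G ring-B dimethyl ether ethylene ketal (macrocyclic phenol, ring D aromatic) | Oc1cccc2c1Oc1cccc(c1)CC1(OCCO1)c1cc(Oc3ccc(CC2)cc3)c(OC)c(OC)c1 | intermediate
24 | marchantin G | O=C1Cc2cccc(c2)Oc2c(O)cccc2CCc2ccc(cc2)Oc2cc1cc(O)c2O | target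

**Step count and risks**

Total step count: 11. Longest linear sequence: 10 steps (from 1 through steps 1, 2 and 4 to 11).

Steps most likely to fail:

Step 9 (bears the label). At millimolar concentration the phenoxide may open the epoxide more slowly than base-induced enolisation and self-aldolisation of the epoxy ketone. Retro-aldol cleavage of the aldolate may also outrun dehydration. Either way oligomers or ring-opened diketones would form instead of the macrocycle. The fallback uses known chemistry, buys ring D aromatic and closes the same bond by SNAr; it sets out from styrene 13 and comes back to the route at phenol 23. Hydroboration of 13 with 9-BBN as in step 7 gives alkylborane 15. B-alkyl Suzuki–Miyaura coupling of 15 (PdCl2(dppf), aq. K3PO4, DMF/THF) with commercial 3-bromo-2-fluorobenzaldehyde (O=Cc1cccc(Br)c1F) should give the fluoro aldehyde F1, in which fluorine sits on the future ether carbon and is activated by the ortho formyl group. CsF in DMF at about 110 °C under high dilution should cleave the silyl ether to the cesium phenoxide F2 (not isolated). This should close the 18-membered ring by intramolecular SNAr displacement of fluoride to give the macrocyclic diaryl ether aldehyde F3. Baeyer–Villiger oxidation with mCPBA/NaHCO3 in CH2Cl2 should give the aryl formate F4, and K2CO3 in MeOH should release phenol 23, from which step 11 follows.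

Step 8. The basic peroxide may remove the aryl silyl ether, after which the freed phenoxide would attack the epoxy ketone intermolecularly at preparative concentration. Conjugate addition of the peroxide to the β,β-disubstituted enone may also stall. The fallback is a neutral, hydroxyl-directed epoxidation; it sets out from enone 16 and comes back to the route at epoxy ketone 17. Luche reduction (NaBH4, CeCl3·7H2O, MeOH, 0 °C) should give the racemic allylic alcohol F5. Epoxidation with t-BuOOH and catalytic VO(acac)2 in CH2Cl2 should deliver oxygen syn to the hydroxyl group and give the cis epoxy alcohol F6. Oxidation with Dess–Martin periodinane buffered with NaHCO3 should then give 17.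

Step 10. The dienol ether may hydrolyse back to 20 before palladation, or β-hydride elimination may be slow, so that Pd(OAc)2 is reduced to palladium metal without turnover of the substrate and ring D stays at the enone level. The fallback replaces palladium by a selenoxide syn-elimination; it sets out from enone 20 and comes back to the route at phenol 23. LiHMDS followed by PhSeCl in THF at −78 °C should give the α′-phenylselanyl enone F7. H2O2/pyridine in CH2Cl2 at 0 °C should give the selenoxide F8, which should eliminate benzeneselenenic acid at room temperature to give dienone 22, the keto tautomer of 23.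

Further compounds
F1 | step 9 | 2-fluoro-3-{2-[4-(2,3-dimethoxy-5-{2-[3-(triisopropylsilyloxy)benzyl]-1,3-dioxolan-2-yl}phenoxy)phenyl]ethyl}benzaldehyde | O=Cc1cccc(CCc2ccc(cc2)Oc2cc(cc(OC)c2OC)C2(Cc3cccc(O[Si](C(C)C)(C(C)C)C(C)C)c3)OCCO2)c1F
F2 | step 9 | cesium phenoxide of F1 after loss of the silyl group (not isolated) | O=Cc1cccc(CCc2ccc(cc2)Oc2cc(cc(OC)c2OC)C2(Cc3cccc([O-])c3)OCCO2)c1F.[Cs+]
F3 | step 9 | macrocyclic diaryl ether aldehyde (formyl group in place of the ring D hydroxyl of 23) | O=Cc1cccc2c1Oc1cccc(c1)CC1(OCCO1)c1cc(Oc3ccc(CC2)cc3)c(OC)c(OC)c1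
F4 | step 9 | macrocyclic aryl formate (formate ester of 23) | O=COc1cccc2c1Oc1cccc(c1)CC1(OCCO1)c1cc(Oc3ccc(CC2)cc3)c(OC)c(OC)c1
F5 | step 8 | rac-3-{2-[4-(2,3-dimethoxy-5-{2-[3-(triisopropylsilyloxy)benzyl]-1,3-dioxolan-2-yl}phenoxy)phenyl]ethyl}cyclohex-2-en-1-ol (one enantiomer drawn) | O[C@@H]1C=C(CCc2ccc(cc2)Oc2cc(cc(OC)c2OC)C2(Cc3cccc(O[Si](C(C)C)(C(C)C)C(C)C)c3)OCCO2)CCC1
F6 | step 8 | racemic cis-2,3-epoxycyclohexan-1-ol corresponding to 17, hydroxyl syn to the epoxide oxygen (one enantiomer drawn) | O[C@@H]1[C@@H]2O[C@]2(CCc2ccc(cc2)Oc2cc(cc(OC)c2OC)C2(Cc3cccc(O[Si](C(C)C)(C(C)C)C(C)C)c3)OCCO2)CCC1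
F7 | step 10 | racemic macrocyclic 6-(phenylselanyl) derivative of enone 20 (one enantiomer drawn) | O=C1[C@@H]([Se]c2ccccc2)CCC2=C1Oc1cccc(c1)CC1(OCCO1)c1cc(Oc3ccc(CC2)cc3)c(OC)c(OC)c1
F8 | step 10 | selenoxide of F7 (mixture of diastereomers at selenium; not isolated) | O=C1[C@@H]([Se](=O)c2ccccc2)CCC2=C1Oc1cccc(c1)CC1(OCCO1)c1cc(Oc3ccc(CC2)cc3)c(OC)c(OC)c1
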